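The route builds the central benzene ring B last, from two open fragments. Its six carbons alternate between oxygen-bearing (the three phenolic C–O) and carbon-bearing (butyryl carbon, CH2 bridge to ring A, CH2 bridge to chromene ring C), exactly the pattern that a vinylketene and an ynol ether assemble. One thermal benzannulation of a cyclobutenone with a siloxyalkyne forms three C–C bonds and ring B, and places each bridge carbon from a different partner. The precursor is a cyclobutenone carrying the chromenylmethyl group at C2 and a silyloxy group at C3; the alkyne brings a methoxymethyl arm that later links enantiopure ring A.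

Key step: step 8

Remark: ring A is the dearomatised acetyl triketone ring with the quaternary carbon, ring B the central butyryl phloroglucinol, ring C the butyryl chromene; MOM = methoxymethyl, TIPS = triisopropylsilyl.
Remark: the quaternary carbon of ring A is read from the SMILES as R; it is made racemic in step 14 and resolved in step 15, and which fraction is R is to be assigned by ECD or X-ray analysis before step 16.
Remark: compounds 27 and 28, methyl propargyl ether and 3-bromo-1-(trimethylsilyl)prop-1-yne are taken as catalogue chemicals; ketene gas is drawn from a ketene generator (acetone pyrolysis).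
Remark: a silyl ether at C3 of the cyclobutenone lets fluoride free both silylated ring B oxygens, and both butyryl groups are installed by ring metalation, because the benzylic methyl ether and the chromene would not tolerate Lewis-acid acylation or dealkylation.

Step 1
Reactants: 1 phloroglucinol; 2 prenal
Product: 3 2,2-dimethyl-2H-chromene-5,7-diol
Conditions: pyridine, 110 °C, 1 in threefold excess
Reagents that add atoms: none
Why: Knoevenagel-type condensation of the enal at a ring carbon, dehydration and oxa-6π electrocyclisation give the chromene (formal [3+3] annulation), and the excess of 1 should suppress a second annulation.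

Step 2
Reactants: 3 2,2-dimethyl-2H-chromene-5,7-diol
Product: 4 5,7-bis(methoxymethoxy)-2,2-dimethyl-2H-chromene
Conditions: NaH, MOMCl, DMF, 0 °C → rt
Reagents that add atoms: chloromethyl methyl ether (MOMCl), COCCl
Why: Williamson O-alkylation of both phenoxides by the hard electrophile installs the acetals that later direct ring metalation.

Step 3
Reactants: 4 5,7-bis(methoxymethoxy)-2,2-dimethyl-2H-chromene
Product: 6 {3-[5,7-bis(methoxymethoxy)-2,2-dimethyl-2H-chromen-6-yl]prop-1-yn-1-yl}trimethylsilane, via 6-lithiochromene 5 (not isolated)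
Conditions: n-BuLi, THF, 0 °C; then CuBr·SMe2 (10 mol %), BrCH2C≡CSiMe3, −40 → 0 °C
Reagents that add atoms: 3-bromo-1-(trimethylsilyl)prop-1-yne, C[Si](C)(C)C#CCBr
Why: Directed ortho-metalation should occur at C6, the only C–H flanked by two chelating MOM ethers (C8 has one MOM and the hindered pyran oxygen), and copper-catalysed SN2 propargylation follows, the silyl cap disfavouring the allenyl product.

Step 4
Reactants: 6 {3-[5,7-bis(methoxymethoxy)-2,2-dimethyl-2H-chromen-6-yl]prop-1-yn-1-yl}trimethylsilane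
Product: 7 5,7-bis(methoxymethoxy)-2,2-dimethyl-6-(prop-2-yn-1-yl)-2H-chromene
Conditions: K2CO3 (cat.), MeOH, 0 °C → rt
Reagents that add atoms: none
Why: Methoxide-catalysed protodesilylation of the alkynylsilane is mild enough to spare the acetals and to avoid propargyl-to-allene isomerisation.

Step 5
Reactants: 7 5,7-bis(methoxymethoxy)-2,2-dimethyl-6-(prop-2-yn-1-yl)-2H-chromene
Product: 10 ({3-[5,7-bis(methoxymethoxy)-2,2-dimethyl-2H-chromen-6-yl]prop-1-yn-1-yl}oxy)triisopropylsilane, via lithium acetylide 8 (not isolated), via lithium ynolate 9 (not isolated)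
Conditions: n-BuLi, THF, −78 °C; LiOOt-Bu (from t-BuOOH and LiN(SiMe3)2), −78 → 0 °C; i-Pr3SiOTf, −78 °C
Reagents that add atoms: tert-butyl hydroperoxide, CC(C)(C)OO; triisopropylsilyl trifluoromethanesulfonate, CC(C)[Si](OS(=O)(=O)C(F)(F)F)(C(C)C)C(C)C
Why: Oxidation of a lithium acetylide by lithium tert-butyl peroxide gives the ynolate, which the bulky silyl triflate captures on oxygen (established siloxyalkyne synthesis).

Step 6
Reactants: 10 ({3-[5,7-bis(methoxymethoxy)-2,2-dimethyl-2H-chromen-6-yl]prop-1-yn-1-yl}oxy)triisopropylsilane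
Product: 11 2-{[5,7-bis(methoxymethoxy)-2,2-dimethyl-2H-chromen-6-yl]methyl}-3-[(triisopropylsilyl)oxy]cyclobut-2-en-1-one
Conditions: CH2=C=O (gas), CH2Cl2, 0 °C → rt
Reagents that add atoms: ketene, C=C=O
Why: [2+2] cycloaddition of ketene with the electron-rich siloxyalkyne joins the ketene carbonyl carbon to the alkyne carbon bearing the arylmethyl group, giving the 3-silyloxycyclobutenone regiospecifically.

Step 7
Reactants: 12 3-methoxyprop-1-yne
Product: 15 [(3-methoxyprop-1-yn-1-yl)oxy]triisopropylsilane, via lithium acetylide 13 (not isolated), via lithium ynolate 14 (not isolated)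
Conditions: n-BuLi, THF, −78 °C; LiOOt-Bu (from t-BuOOH and LiN(SiMe3)2), −78 → 0 °C; i-Pr3SiOTf, −78 °C
Reagents that add atoms: tert-butyl hydroperoxide, CC(C)(C)OO; triisopropylsilyl trifluoromethanesulfonate, CC(C)[Si](OS(=O)(=O)C(F)(F)F)(C(C)C)C(C)C
Why: The same acetylide oxidation and O-silylation as in step 5 turns the propargyl ether into the siloxyalkyne that carries the future ring A bridge carbon.

Step 8
Reactants: 11 2-{[5,7-bis(methoxymethoxy)-2,2-dimethyl-2H-chromen-6-yl]methyl}-3-[(triisopropylsilyl)oxy]cyclobut-2-en-1-one; 15 [(3-methoxyprop-1-yn-1-yl)oxy]triisopropylsilane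
Product: 20 4-{[5,7-bis(methoxymethoxy)-2,2-dimethyl-2H-chromen-6-yl]methyl}-2-(methoxymethyl)-3,5-bis[(triisopropylsilyl)oxy]phenol, via vinylketene 16 (not isolated), via vinylcyclobutenone 17 (not isolated), via dienylketene 18 (not isolated), via cyclohexadienone 19 (not isolated)
Conditions: toluene, 110 °C, argon, 15 (2 equiv), slow addition of 11
Reagents that add atoms: none
Why: Proposed new method: a 3-silyloxy-2-alkylcyclobutenone has not been shown as the vinylketene source, the closest known reaction being the Danheiser benzannulation of 3-alkyl- or 3-arylcyclobutenones with siloxyalkynes to resorcinol monosilyl ethers; by the same mechanism, thermal 4π ring opening of 11 should give vinylketene 16, whose electrophilic ketene carbon adds to the nucleophilic alkyne carbon of 15 in a [2+2] step to give 17. A second 4π opening gives dienylketene 18, and ring B then closes by a thermal disrotatory 6π electrocyclisation between the ketene carbon and the terminal CH2, after which dienone 19 tautomerises to the phenol. No stereocentre survives, since the quaternary carbon of 17 is lost on reopening. The selectivity needed is regiochemical only and is secured by the polarity of the partners: the siloxyalkyne is nucleophilic at the carbon bearing CH2OMe and the ketene electrophilic at its carbonyl carbon, so the new OH and one silyloxy group flank the methoxymethyl carbon, the chromenylmethyl carbon sits between the two silyloxy groups and the only C–H lies between silyloxy and OH. An excess of 15 and slow addition of 11 should keep the product phenol from trapping the ketene.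

Step 9
Reactants: 20 4-{[5,7-bis(methoxymethoxy)-2,2-dimethyl-2H-chromen-6-yl]methyl}-2-(methoxymethyl)-3,5-bis[(triisopropylsilyl)oxy]phenol
Product: 21 5,7-bis(methoxymethoxy)-6-{[3-(methoxymethyl)-4-(methoxymethoxy)-2,6-bis[(triisopropylsilyl)oxy]phenyl]methyl}-2,2-dimethyl-2H-chromene
Conditions: NaH, MOMCl, THF, 0 °C
Reagents that add atoms: chloromethyl methyl ether (MOMCl), COCCl
Why: Williamson O-alkylation of the single free phenol turns it into the directing group for metalation of the adjacent ring B C–H.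

Step 10
Reactants: 21 5,7-bis(methoxymethoxy)-6-{[3-(methoxymethyl)-4-(methoxymethoxy)-2,6-bis[(triisopropylsilyl)oxy]phenyl]methyl}-2,2-dimethyl-2H-chromene
Product: 23 1-[3-({8-(1-hydroxybutyl)-5,7-bis(methoxymethoxy)-2,2-dimethyl-2H-chromen-6-yl}methyl)-5-(methoxymethyl)-6-(methoxymethoxy)-2,4-bis[(triisopropylsilyl)oxy]phenyl]butan-1-ol (mixture of diastereomers), via dilithio species 22 (not isolated)
Conditions: s-BuLi (2.6 equiv), TMEDA, THF, −78 °C; PrCHO, −78 °C; AcOH/THF, −78 °C
Reagents that add atoms: butanal, CCCC=O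
Why: Twofold directed ortho-metalation at the only two ring C–H bonds left, each next to a MOM ether (chromene C8 and the ring B C–H), followed by addition to butanal and a cold quench, should outrun silyl migration and benzylic metalation; the two carbinol centres form unselectively and are erased in step 11.

Step 11
Reactants: 23 the bis-carbinol from step 10
Product: 24 1-[3-({8-butanoyl-5,7-bis(methoxymethoxy)-2,2-dimethyl-2H-chromen-6-yl}methyl)-5-(methoxymethyl)-6-(methoxymethoxy)-2,4-bis[(triisopropylsilyl)oxy]phenyl]butan-1-one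
Conditions: Dess–Martin periodinane, CH2Cl2, rt
Reagents that add atoms: none
Why: Dess–Martin oxidation converts both benzylic alcohols into the aryl propyl ketones under conditions that the acetals, silyl ethers, benzylic ether and chromene should tolerate.

Step 12
Reactants: 24 the bis-silyl diketone
Product: 25 1-[3-({8-butanoyl-5,7-bis(methoxymethoxy)-2,2-dimethyl-2H-chromen-6-yl}methyl)-2,4-dihydroxy-5-(methoxymethyl)-6-(methoxymethoxy)phenyl]butan-1-one
Conditions: Bu4NF, AcOH, THF, 0 °C
Reagents that add atoms: none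
Why: Fluoride cleaves both aryl silyl ethers, and the acetic acid buffer should keep the freed ortho-hydroxybenzyl ether from losing methoxide.

Step 13
Reactants: 25 the tris-MOM diketone
Product: 26 1-[3-({8-butanoyl-5,7-dihydroxy-2,2-dimethyl-2H-chromen-6-yl}methyl)-2,4,6-trihydroxy-5-(methoxymethyl)phenyl]butan-1-one
Conditions: HCl (cat.), MeOH, 40 °C
Reagents that add atoms: none
Why: Acid-catalysed transacetalisation removes the three MOM groups, while in methanol any ionisation of the benzylic methyl ether is degenerate and no ring C–H remains to be alkylated.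

Step 14
Reactants: 27 1-(2,4,6-trihydroxy-3-methylphenyl)ethan-1-one; 28 geranyl bromide
Product: 29 rac-2-acetyl-3,5-dihydroxy-4-methyl-4-[(2E)-3,7-dimethylocta-2,6-dien-1-yl]cyclohexa-2,5-dien-1-one
Conditions: NaOMe, MeOH, 0 °C → rt
Reagents that add atoms: none
Why: Alkylative dearomatisation by SN2 attack of the phloroglucinol anion at its methyl-bearing carbon (the more electron-rich ring carbon, as in the gem-dimethylation that leads to filicinic acids) creates the quaternary carbon as a racemate and leaves the E alkene untouched.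

Step 15
Reactants: 29 racemic ring A triketone
Product: 30 (4R)-2-acetyl-3,5-dihydroxy-4-methyl-4-[(2E)-3,7-dimethylocta-2,6-dien-1-yl]cyclohexa-2,5-dien-1-one
Conditions: preparative SFC, amylose tris(3,5-dimethylphenylcarbamate) phase, CO2/MeOH (0.1 % HCO2H)
Reagents that add atoms: none
Why: Resolution on a chiral stationary phase separates the enantiomers and the R fraction is kept, which fixes the only stereocentre of the target at a carbon that bears no hydrogen and cannot epimerise later.

Step 16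
Reactants: 26 ring B–ring C fragment with the methoxymethyl arm; 30 (R)-ring A triketone
Product: 32 target CNP0103039.1, via o-quinone methide 31 (not isolated)
Conditions: 1,4-dioxane, 5 Å MS, 80 °C, argon
Reagents that add atoms: none
Why: Thermal loss of methanol from the ortho-hydroxybenzyl methyl ether gives the ring B o-quinone methide, and Michael addition of C6 of the ring A enol (its only unsubstituted nucleophilic carbon) forms the second methylene bridge without touching the quaternary stereocentre.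

Compound list
1 | phloroglucinol (benzene-1,3,5-triol) | Oc1cc(O)cc(O)c1 | starting material
2 | prenal (3-methylbut-2-enal) | CC(C)=CC=O | starting material
3 | 2,2-dimethyl-2H-chromene-5,7-diol | CC1(C)C=Cc2c(O)cc(O)cc2O1 | intermediate
4 | 5,7-bis(methoxymethoxy)-2,2-dimethyl-2H-chromene | COCOc1cc(OCOC)c2C=CC(C)(C)Oc2c1 | intermediate
5 | [5,7-bis(methoxymethoxy)-2,2-dimethyl-2H-chromen-6-yl]lithium (not isolated) | [Li]c1c(OCOC)cc2OC(C)(C)C=Cc2c1OCOC | intermediate
6 | {3-[5,7-bis(methoxymethoxy)-2,2-dimethyl-2H-chromen-6-yl]prop-1-yn-1-yl}trimethylsilane | C[Si](C)(C)C#CCc1c(OCOC)cc2OC(C)(C)C=Cc2c1OCOC | intermediate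
7 | 5,7-bis(methoxymethoxy)-2,2-dimethyl-6-(prop-2-yn-1-yl)-2H-chromene | C#CCc1c(OCOC)cc2OC(C)(C)C=Cc2c1OCOC | intermediate
8 | {3-[5,7-bis(methoxymethoxy)-2,2-dimethyl-2H-chromen-6-yl]prop-1-yn-1-yl}lithium (not isolated) | [Li]C#CCc1c(OCOC)cc2OC(C)(C)C=Cc2c1OCOC | intermediate
9 | lithium 3-[5,7-bis(methoxymethoxy)-2,2-dimethyl-2H-chromen-6-yl]prop-1-yn-1-olate (not isolated) | [Li]OC#CCc1c(OCOC)cc2OC(C)(C)C=Cc2c1OCOC | intermediate
10 | ({3-[5,7-bis(methoxymethoxy)-2,2-dimethyl-2H-chromen-6-yl]prop-1-yn-1-yl}oxy)triisopropylsilane | CC(C)[Si](OC#CCc1c(OCOC)cc2OC(C)(C)C=Cc2c1OCOC)(C(C)C)C(C)C | intermediate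
11 | 2-{[5,7-bis(methoxymethoxy)-2,2-dimethyl-2H-chromen-6-yl]methyl}-3-[(triisopropylsilyl)oxy]cyclobut-2-en-1-one | O=C1CC(O[Si](C(C)C)(C(C)C)C(C)C)=C1Cc2c(OCOC)cc3OC(C)(C)C=Cc3c2OCOC | intermediate
12 | 3-methoxyprop-1-yne (methyl propargyl ether) | COCC#C | starting material
13 | (3-methoxyprop-1-yn-1-yl)lithium (not isolated) | [Li]C#CCOC | intermediate
14 | lithium 3-methoxyprop-1-yn-1-olate (not isolated) | [Li]OC#CCOC | intermediate
15 | [(3-methoxyprop-1-yn-1-yl)oxy]triisopropylsilane | COCC#CO[Si](C(C)C)(C(C)C)C(C)C | intermediate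
16 | 2-{[5,7-bis(methoxymethoxy)-2,2-dimethyl-2H-chromen-6-yl]methyl}-3-[(triisopropylsilyl)oxy]buta-1,3-dien-1-one (vinylketene, not isolated) | O=C=C(Cc1c(OCOC)cc2OC(C)(C)C=Cc2c1OCOC)C(=C)O[Si](C(C)C)(C(C)C)C(C)C | intermediate
17 | rac-4-{[5,7-bis(methoxymethoxy)-2,2-dimethyl-2H-chromen-6-yl]methyl}-2-(methoxymethyl)-3-[(triisopropylsilyl)oxy]-4-{1-[(triisopropylsilyl)oxy]ethenyl}cyclobut-2-en-1-one (not isolated) | O=C1C(COC)=C(O[Si](C(C)C)(C(C)C)C(C)C)C1(Cc2c(OCOC)cc3OC(C)(C)C=Cc3c2OCOC)C(=C)O[Si](C(C)C)(C(C)C)C(C)C | intermediate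
18 | (3E)-4-{[5,7-bis(methoxymethoxy)-2,2-dimethyl-2H-chromen-6-yl]methyl}-2-(methoxymethyl)-3,5-bis[(triisopropylsilyl)oxy]hexa-1,3,5-trien-1-one (dienylketene, not isolated) | O=C=C(COC)/C(O[Si](C(C)C)(C(C)C)C(C)C)=C(/Cc1c(OCOC)cc2OC(C)(C)C=Cc2c1OCOC)C(=C)O[Si](C(C)C)(C(C)C)C(C)C | intermediate
19 | 4-{[5,7-bis(methoxymethoxy)-2,2-dimethyl-2H-chromen-6-yl]methyl}-2-(methoxymethyl)-3,5-bis[(triisopropylsilyl)oxy]cyclohexa-2,4-dien-1-one (not isolated) | O=C1CC(O[Si](C(C)C)(C(C)C)C(C)C)=C(Cc2c(OCOC)cc3OC(C)(C)C=Cc3c2OCOC)C(O[Si](C(C)C)(C(C)C)C(C)C)=C1COC | intermediate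
20 | 4-{[5,7-bis(methoxymethoxy)-2,2-dimethyl-2H-chromen-6-yl]methyl}-2-(methoxymethyl)-3,5-bis[(triisopropylsilyl)oxy]phenol | COCc1c(O)cc(O[Si](C(C)C)(C(C)C)C(C)C)c(Cc2c(OCOC)cc3OC(C)(C)C=Cc3c2OCOC)c1O[Si](C(C)C)(C(C)C)C(C)C | intermediate
21 | 5,7-bis(methoxymethoxy)-6-{[3-(methoxymethyl)-4-(methoxymethoxy)-2,6-bis[(triisopropylsilyl)oxy]phenyl]methyl}-2,2-dimethyl-2H-chromene | COCc1c(OCOC)cc(O[Si](C(C)C)(C(C)C)C(C)C)c(Cc2c(OCOC)cc3OC(C)(C)C=Cc3c2OCOC)c1O[Si](C(C)C)(C(C)C)C(C)C | intermediate
22 | dilithio derivative of 21, lithium at chromene C8 and at the ring B C–H carbon (not isolated) | COCc1c(OCOC)c([Li])c(O[Si](C(C)C)(C(C)C)C(C)C)c(Cc2c(OCOC)c([Li])c3OC(C)(C)C=Cc3c2OCOC)c1O[Si](C(C)C)(C(C)C)C(C)C | intermediate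
23 | 1-[3-({8-(1-hydroxybutyl)-5,7-bis(methoxymethoxy)-2,2-dimethyl-2H-chromen-6-yl}methyl)-5-(methoxymethyl)-6-(methoxymethoxy)-2,4-bis[(triisopropylsilyl)oxy]phenyl]butan-1-ol (mixture of diastereomers) | CCCC(O)c1c(OCOC)c(COC)c(O[Si](C(C)C)(C(C)C)C(C)C)c(Cc2c(OCOC)c(C(O)CCC)c3OC(C)(C)C=Cc3c2OCOC)c1O[Si](C(C)C)(C(C)C)C(C)C | intermediate
24 | 1-[3-({8-butanoyl-5,7-bis(methoxymethoxy)-2,2-dimethyl-2H-chromen-6-yl}methyl)-5-(methoxymethyl)-6-(methoxymethoxy)-2,4-bis[(triisopropylsilyl)oxy]phenyl]butan-1-one | CCCC(=O)c1c(OCOC)c(COC)c(O[Si](C(C)C)(C(C)C)C(C)C)c(Cc2c(OCOC)c(C(=O)CCC)c3OC(C)(C)C=Cc3c2OCOC)c1O[Si](C(C)C)(C(C)C)C(C)C | intermediate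
25 | 1-[3-({8-butanoyl-5,7-bis(methoxymethoxy)-2,2-dimethyl-2H-chromen-6-yl}methyl)-2,4-dihydroxy-5-(methoxymethyl)-6-(methoxymethoxy)phenyl]butan-1-one | CCCC(=O)c1c(OCOC)c(COC)c(O)c(Cc2c(OCOC)c(C(=O)CCC)c3OC(C)(C)C=Cc3c2OCOC)c1O | intermediate
26 | 1-[3-({8-butanoyl-5,7-dihydroxy-2,2-dimethyl-2H-chromen-6-yl}methyl)-2,4,6-trihydroxy-5-(methoxymethyl)phenyl]butan-1-one | CCCC(=O)c1c(O)c(COC)c(O)c(Cc2c(O)c(C(=O)CCC)c3OC(C)(C)C=Cc3c2O)c1O | intermediate
27 | 1-(2,4,6-trihydroxy-3-methylphenyl)ethan-1-one | CC(=O)c1c(O)cc(O)c(C)c1O | starting material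
28 | geranyl bromide, (2E)-1-bromo-3,7-dimethylocta-2,6-diene | BrC/C=C(\C)CCC=C(C)C | starting material
29 | rac-2-acetyl-3,5-dihydroxy-4-methyl-4-[(2E)-3,7-dimethylocta-2,6-dien-1-yl]cyclohexa-2,5-dien-1-one | C1=C(O)C(C)(C/C=C(\C)CCC=C(C)C)C(O)=C(C(C)=O)C1=O | intermediate
30 | (4R)-2-acetyl-3,5-dihydroxy-4-methyl-4-[(2E)-3,7-dimethylocta-2,6-dien-1-yl]cyclohexa-2,5-dien-1-one | C1=C(O)[C@@](C)(C/C=C(\C)CCC=C(C)C)C(O)=C(C(C)=O)C1=O | intermediate
31 | ring B o-quinone methide of 26: 2-butanoyl-4-({8-butanoyl-5,7-dihydroxy-2,2-dimethyl-2H-chromen-6-yl}methyl)-3,5-dihydroxy-6-methylidenecyclohexa-2,4-dien-1-one (not isolated) | C=C1C(=O)C(C(=O)CCC)=C(O)C(Cc2c(O)c(C(=O)CCC)c3OC(C)(C)C=Cc3c2O)=C1O | intermediate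
32 | CNP0103039.1: 1-[3-({(3R)-5-acetyl-3-[(2E)-3,7-dimethylocta-2,6-dien-1-yl]-2,4-dihydroxy-3-methyl-6-oxocyclohexa-1,4-dien-1-yl}methyl)-5-({8-butanoyl-5,7-dihydroxy-2,2-dimethyl-2H-chromen-6-yl}methyl)-2,4,6-trihydroxyphenyl]butan-1-one | CCCC(=O)c1c(O)c(CC2=C(O)[C@@](C)(C/C=C(\C)CCC=C(C)C)C(O)=C(C(C)=O)C2=O)c(O)c(Cc2c(O)c3c(c(C(=O)CCC)c2O)OC(C)(C)C=C3)c1O | target

Total step count: 16.
Longest linear sequence: 13 steps (steps 1–6, 8–13 and 16); step 7 and steps 14–15 are side branches.

Steps most likely to fail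

Step 8. The donor-stabilised cyclobutenone may open only at temperatures where the siloxyalkyne isomerises to a silylketene, or the vinylketene may be captured by the product phenol faster than by the alkyne. The fallback sets out from prenal 2 and comes back to the route at target 32, using the classical Mannich and o-quinone methide chemistry of acylphloroglucinols. Chromene annulation of 2 with commercial 1-(2,4,6-trihydroxyphenyl)butan-1-one (CCCC(=O)c1c(O)cc(O)cc1O; pyridine, 110 °C) and removal of the 6-acyl regioisomer would give 1-(5,7-dihydroxy-2,2-dimethyl-2H-chromen-8-yl)butan-1-one F1. A Mannich reaction at its only free ring carbon (Me2N=CH2+ I−, CH2Cl2) would give 1-{6-[(dimethylamino)methyl]-5,7-dihydroxy-2,2-dimethyl-2H-chromen-8-yl}butan-1-one F2. Heating F2 with an excess of the same butyrylphloroglucinol in dioxane would give 1-[3-({8-butanoyl-5,7-dihydroxy-2,2-dimethyl-2H-chromen-6-yl}methyl)-2,4,6-trihydroxyphenyl]butan-1-one F3. A second Mannich reaction at the last free carbon of ring B would give 1-[3-({8-butanoyl-5,7-dihydroxy-2,2-dimethyl-2H-chromen-6-yl}methyl)-5-[(dimethylamino)methyl]-2,4,6-trihydroxyphenyl]butan-1-one F4, and heating F4 with 30 in dioxane would give 32.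

Step 10. The second metalation may stay incomplete, benzylic deprotonation at the diarylmethane or methoxymethyl CH2 may compete, or the silyl group next to the ring B aryllithium may migrate from oxygen to carbon. The fallback sets out from 20 and comes back at 23, replacing deprotonation by halogen–lithium exchange. NBS (2 equiv, CH2Cl2, −20 °C) would brominate the two electron-rich ring C–H positions to give 2-bromo-4-{[8-bromo-5,7-bis(methoxymethoxy)-2,2-dimethyl-2H-chromen-6-yl]methyl}-6-(methoxymethyl)-3,5-bis[(triisopropylsilyl)oxy]phenol F5. NaH and MOMCl would give 8-bromo-6-{[3-bromo-5-(methoxymethyl)-4-(methoxymethoxy)-2,6-bis[(triisopropylsilyl)oxy]phenyl]methyl}-5,7-bis(methoxymethoxy)-2,2-dimethyl-2H-chromene F6. Twofold bromine–lithium exchange (t-BuLi, THF, −78 °C, a few minutes) followed at once by butanal and a cold AcOH quench would give 23.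

Step 14. Alkylation may take place at the unsubstituted ring carbon or on oxygen instead of at the methyl-bearing carbon, so that the dearomatising site selectivity is poor. The fallback sets out from 27 and comes back at 29, blocking the free carbon first. NBS (MeCN, 0 °C) would give 1-(3-bromo-2,4,6-trihydroxy-5-methylphenyl)ethan-1-one F7. Geranylation with 28 (NaOMe, MeOH) can then occur on carbon only at the methyl-bearing position, giving rac-2-acetyl-6-bromo-3,5-dihydroxy-4-methyl-4-[(2E)-3,7-dimethylocta-2,6-dien-1-yl]cyclohexa-2,5-dien-1-one F8. Reductive removal of the bromine from the 1,3-dicarbonyl carbon (Zn, AcOH, rt) would return 29.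

Further compounds
F1 | step 8 | 1-(5,7-dihydroxy-2,2-dimethyl-2H-chromen-8-yl)butan-1-one | CCCC(=O)c1c(O)cc(O)c2C=CC(C)(C)Oc12
F2 | step 8 | 1-{6-[(dimethylamino)methyl]-5,7-dihydroxy-2,2-dimethyl-2H-chromen-8-yl}butan-1-one | CCCC(=O)c1c(O)c(CN(C)C)c(O)c2C=CC(C)(C)Oc12
F3 | step 8 | 1-[3-({8-butanoyl-5,7-dihydroxy-2,2-dimethyl-2H-chromen-6-yl}methyl)-2,4,6-trihydroxyphenyl]butan-1-one | CCCC(=O)c1c(O)cc(O)c(Cc2c(O)c(C(=O)CCC)c3OC(C)(C)C=Cc3c2O)c1O
F4 | step 8 | 1-[3-({8-butanoyl-5,7-dihydroxy-2,2-dimethyl-2H-chromen-6-yl}methyl)-5-[(dimethylamino)methyl]-2,4,6-trihydroxyphenyl]butan-1-one | CCCC(=O)c1c(O)c(CN(C)C)c(O)c(Cc2c(O)c(C(=O)CCC)c3OC(C)(C)C=Cc3c2O)c1O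
F5 | step 10 | 2-bromo-4-{[8-bromo-5,7-bis(methoxymethoxy)-2,2-dimethyl-2H-chromen-6-yl]methyl}-6-(methoxymethyl)-3,5-bis[(triisopropylsilyl)oxy]phenol | COCc1c(O)c(Br)c(O[Si](C(C)C)(C(C)C)C(C)C)c(Cc2c(OCOC)c(Br)c3OC(C)(C)C=Cc3c2OCOC)c1O[Si](C(C)C)(C(C)C)C(C)C
F6 | step 10 | 8-bromo-6-{[3-bromo-5-(methoxymethyl)-4-(methoxymethoxy)-2,6-bis[(triisopropylsilyl)oxy]phenyl]methyl}-5,7-bis(methoxymethoxy)-2,2-dimethyl-2H-chromene | COCc1c(OCOC)c(Br)c(O[Si](C(C)C)(C(C)C)C(C)C)c(Cc2c(OCOC)c(Br)c3OC(C)(C)C=Cc3c2OCOC)c1O[Si](C(C)C)(C(C)C)C(C)C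
F7 | step 14 | 1-(3-bromo-2,4,6-trihydroxy-5-methylphenyl)ethan-1-one | CC(=O)c1c(O)c(Br)c(O)c(C)c1O
F8 | step 14 | rac-2-acetyl-6-bromo-3,5-dihydroxy-4-methyl-4-[(2E)-3,7-dimethylocta-2,6-dien-1-yl]cyclohexa-2,5-dien-1-one | CC(=O)C1=C(O)C(C)(C/C=C(\C)CCC=C(C)C)C(O)=C(Br)C1=O
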